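**Plan**
Ring numbering used below: C1 = ketone carbon, C2 = C(CH2OH), C3 = CH=, C4 = CH–O–propanoyl, C5 = CH–isopropyl, C6 = CH–O–enoyl.
Retrosynthesis cuts the C6–O and C4–O acyl bonds (the latter together with return of C6 to a ketone), masks C1=O as a 1,3-dithiane, then cuts the ring at C1–C2 and C4–C5.
Enabling feature: C2, C3, C4 and the CH2O group are a 4-oxybut-2-ynal, whose β-carbon (C2) and CHO carbon (C4) are 1,3-electrophiles. C1 and C5 both flank C6, so with C6 as a ketone and C1 as a dithiane carbon they are 1,3-nucleophiles; the quaternary dithiane carbon also blocks aromatisation.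
Forward: acyl dithiane 4 and ynal 8 are joined and the only ring is closed in one domino Michael/aldol [3+3] annulation; Evans–Tishchenko reduction, dithiane hydrolysis, esterification and desilylation follow.
Stereochemistry: C4 and C5 are set together in the catalyst-controlled ring-closing aldol (cis, from a Z enolate in a closed transition state); C6 is relayed from C4–O by intramolecular hydride delivery (1,3-anti).

Key step: step 3

Assumption: the (S,S) ligand is taken to favour the (8S,9S) enantiomer of 10; if the opposite sense is found, the (R,R) ligand is used instead.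

Step 1
Reactants: 1 1,3-dithiane; 2 methyl 3-methylbutanoate
Product: 4 1-(1,3-dithian-2-yl)-3-methylbutan-1-one, via 2-lithio-1,3-dithiane 3 (not isolated)
Conditions: 1 (2.1 equiv), n-BuLi (2.0 equiv), THF, −30 °C; then 2 (1.0 equiv), −78 → 0 °C; AcOH quench
Reagents that add atoms: none
Why: Corey–Seebach acylation, in which lithiated dithiane 3 adds to the ester and the second equivalent of 3 deprotonates the C–H acidic 2-acyl dithiane as it forms, so that no second addition occurs; no stereocenter is formed.

Step 2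
Reactants: 5 tert-butyldimethyl(prop-2-yn-1-yloxy)silane
Product: 8 4-[(tert-butyldimethylsilyl)oxy]but-2-ynal, via lithium acetylide 6 (not isolated), via lithium hemiaminal alkoxide 7 (not isolated)
Conditions: n-BuLi, THF, −78 °C; DMF, −78 → 0 °C; inverse quench into aq. KH2PO4/MTBE, 0 °C
Reagents that add atoms: N,N-dimethylformamide, CN(C)C=O
Why: Formylation of a lithium acetylide with DMF, where the hemiaminal alkoxide 7 persists until the buffered inverse quench and the base-sensitive ynal is released without conjugate addition of dimethylamine.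

Step 3
Reactants: 4 1-(1,3-dithian-2-yl)-3-methylbutan-1-one; 8 4-[(tert-butyldimethylsilyl)oxy]but-2-ynal
Product: 10 (8S,9S)-11-{[(tert-butyldimethylsilyl)oxy]methyl}-9-hydroxy-8-(propan-2-yl)-1,5-dithiaspiro[5.5]undec-10-en-7-one, via (Z)-enal Michael adduct 9 (not isolated)
Conditions: ZnEt2 (20 mol %), (S,S)-ProPhenol ligand [2,6-bis{[(2S)-2-(hydroxydiphenylmethyl)pyrrolidin-1-yl]methyl}-4-methylphenol] (10 mol %), 4 Å MS, THF, 0 °C → rt, slow addition of 8
Reagents that add atoms: none
Why: Proposed new method: the dinuclear zinc alkoxide deprotonates the C–H acid 4 (flanked by two sulfur atoms and the carbonyl) and the soft zinc enolate adds 1,4 to ynal 8 (C1–C2 bond), protonation of the zinc allenolate gives enal 9, and the same catalyst then enolises the ketone towards its only remaining enolisable α-carbon and adds it to the aldehyde (C4–C5 bond). The closest known reaction types are the base- or amine-catalysed domino Michael/aldol [3+3] annulation of β-keto ester-type 1,3-bisnucleophiles with enals, the conjugate addition of 1,3-dicarbonyl C–H acids to ynals and ynones, and the zinc–ProPhenol direct aldol and Michael reactions of unactivated ketones. The only ring is closed in a 6-(enolendo)-exo-trig aldol. The two new stereocenters C4 and C5 arise together: the quaternary dithiane carbon enforces the Z enolate, and with enolate oxygen and aldehyde oxygen held on the two zinc atoms the tether must lie on the opposite side, which places OH axial and isopropyl equatorial (cis), while the chiral pocket of the ligand selects one of the two mirror-image transition states. The step needs 1,4- over 1,2-addition (the 1,2-adduct of a hindered stabilised carbanion reverts), the Z enal (E and Z equilibrate through the zinc dienolate and only Z can cyclise), and no dehydration or aromatisation (mild conditions; the quaternary dithiane carbon cannot enolise).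

Step 4
Reactants: 10 (8S,9S)-11-{[(tert-butyldimethylsilyl)oxy]methyl}-9-hydroxy-8-(propan-2-yl)-1,5-dithiaspiro[5.5]undec-10-en-7-one
Product: 12 (7R,8R,9S)-11-{[(tert-butyldimethylsilyl)oxy]methyl}-7-hydroxy-8-(propan-2-yl)-1,5-dithiaspiro[5.5]undec-10-en-9-yl propanoate (locants as in 10), via propanal hemiacetal 11 (not isolated)
Conditions: EtCHO (6 equiv), SmI2 (30 mol %), THF, −10 °C
Reagents that add atoms: propanal, CCC=O
Why: Evans–Tishchenko reduction, in which the samarium-bound propanal hemiacetal 11 of the axial C4–OH delivers hydride intramolecularly to the same face of the C6 ketone, so that the new carbinol is anti to C4–O and trans to isopropyl, the propanoate ends up on C4–O only, and the trans-1,3 ring geometry prevents acyl migration.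

Step 5
Reactants: 12 (7R,8R,9S)-11-{[(tert-butyldimethylsilyl)oxy]methyl}-7-hydroxy-8-(propan-2-yl)-1,5-dithiaspiro[5.5]undec-10-en-9-yl propanoate
Product: 13 (1S,5R,6R)-3-{[(tert-butyldimethylsilyl)oxy]methyl}-5-hydroxy-4-oxo-6-(propan-2-yl)cyclohex-2-en-1-yl propanoate
Conditions: PhI(OCOCF3)2 (1.5 equiv), NaHCO3, MeCN–H2O (9:1), 0 °C
Reagents that add atoms: water, O
Why: Oxidative hydrolysis of the S,S-acetal with a hypervalent iodine reagent unmasks the C1 ketone as the conjugated enone, while the secondary alcohol, allylic ester and silyl ether should survive the brief buffered conditions and no stereocenter is touched.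

Step 6
Reactants: 14 [(tert-butyldimethylsilyl)oxy]acetaldehyde; 15 ethyl 2-(triphenylphosphoranylidene)propanoate
Product: 16 ethyl (2E)-4-[(tert-butyldimethylsilyl)oxy]-2-methylbut-2-enoate
Conditions: CH2Cl2, rt
Reagents that add atoms: none
Why: Wittig olefination with a stabilised α-branched ylide, which should give the (E)-trisubstituted enoate because oxaphosphetane formation is reversible and the ester ends up trans to the CH2O group.

Step 7
Reactants: 16 ethyl (2E)-4-[(tert-butyldimethylsilyl)oxy]-2-methylbut-2-enoate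
Product: 17 (2E)-4-[(tert-butyldimethylsilyl)oxy]-2-methylbut-2-enoic acid
Conditions: LiOH, THF–H2O, 0 °C → rt; then dilute HCl to pH 4
Reagents that add atoms: lithium hydroxide, [Li+].[OH-]
Why: Saponification of the ethyl ester, which the primary silyl ether and the alkene geometry should tolerate at low temperature with mild acidification.

Step 8
Reactants: 17 (2E)-4-[(tert-butyldimethylsilyl)oxy]-2-methylbut-2-enoic acid; 13 (1S,5R,6R)-3-{[(tert-butyldimethylsilyl)oxy]methyl}-5-hydroxy-4-oxo-6-(propan-2-yl)cyclohex-2-en-1-yl propanoate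
Product: 19 (1R,5S,6S)-3-{[(tert-butyldimethylsilyl)oxy]methyl}-2-oxo-5-(propanoyloxy)-6-(propan-2-yl)cyclohex-3-en-1-yl (2E)-4-[(tert-butyldimethylsilyl)oxy]-2-methylbut-2-enoate, via mixed anhydride 18 (not isolated)
Conditions: 17, 2,4,6-trichlorobenzoyl chloride, Et3N, THF, rt; then 13, DMAP (cat.), toluene, rt
Reagents that add atoms: none
Why: Yamaguchi esterification, in which DMAP attacks the less hindered enoyl carbonyl of mixed anhydride 18 and the acylpyridinium acylates the single free hydroxyl; C6 keeps its configuration, and the equatorial ester is also the thermodynamic epimer.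

Step 9
Reactants: 19 (1R,5S,6S)-3-{[(tert-butyldimethylsilyl)oxy]methyl}-2-oxo-5-(propanoyloxy)-6-(propan-2-yl)cyclohex-3-en-1-yl (2E)-4-[(tert-butyldimethylsilyl)oxy]-2-methylbut-2-enoate
Product: 20 (1R,5S,6S)-3-(hydroxymethyl)-2-oxo-5-(propanoyloxy)-6-(propan-2-yl)cyclohex-3-en-1-yl (2E)-4-hydroxy-2-methylbut-2-enoate
Conditions: HF·pyridine, pyridine, THF, 0 °C → rt
Reagents that add atoms: none
Why: Fluoride-mediated cleavage of both primary silyl ethers under buffered non-basic conditions, which should spare the two esters and the enone and avoid acyl migration.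

**Compound list**
1 | 1,3-dithiane | C1CSCSC1 | starting material
2 | methyl 3-methylbutanoate | CC(C)CC(=O)OC | starting material
3 | 2-lithio-1,3-dithiane | [Li]C1SCCCS1 | intermediate
4 | 1-(1,3-dithian-2-yl)-3-methylbutan-1-one | CC(C)CC(=O)C1SCCCS1 | intermediate
5 | tert-butyldimethyl(prop-2-yn-1-yloxy)silane | C#CCO[Si](C)(C)C(C)(C)C | starting material
6 | {3-[(tert-butyldimethylsilyl)oxy]prop-1-yn-1-yl}lithium | [Li]C#CCO[Si](C)(C)C(C)(C)C | intermediate
7 | lithium 4-[(tert-butyldimethylsilyl)oxy]-1-(dimethylamino)but-2-yn-1-olate | [Li]OC(N(C)C)C#CCO[Si](C)(C)C(C)(C)C | intermediate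
8 | 4-[(tert-butyldimethylsilyl)oxy]but-2-ynal | O=CC#CCO[Si](C)(C)C(C)(C)C | intermediate
9 | (2Z)-4-[(tert-butyldimethylsilyl)oxy]-3-[2-(3-methylbutanoyl)-1,3-dithian-2-yl]but-2-enal | O=C/C=C(\C1(SCCCS1)C(=O)CC(C)C)CO[Si](C)(C)C(C)(C)C | intermediate
10 | (8S,9S)-11-{[(tert-butyldimethylsilyl)oxy]methyl}-9-hydroxy-8-(propan-2-yl)-1,5-dithiaspiro[5.5]undec-10-en-7-one | O[C@H]1C=C(CO[Si](C)(C)C(C)(C)C)C2(SCCCS2)C(=O)[C@H]1C(C)C | intermediate
11 | (8S,9S)-11-{[(tert-butyldimethylsilyl)oxy]methyl}-9-(1-hydroxypropoxy)-8-(propan-2-yl)-1,5-dithiaspiro[5.5]undec-10-en-7-one (hemiacetal carbon of either configuration, present as its samarium alkoxide) | CCC(O)O[C@H]1C=C(CO[Si](C)(C)C(C)(C)C)C2(SCCCS2)C(=O)[C@H]1C(C)C | intermediate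
12 | (7R,8R,9S)-11-{[(tert-butyldimethylsilyl)oxy]methyl}-7-hydroxy-8-(propan-2-yl)-1,5-dithiaspiro[5.5]undec-10-en-9-yl propanoate (locants as in 10) | CCC(=O)O[C@H]1C=C(CO[Si](C)(C)C(C)(C)C)C2(SCCCS2)[C@H](O)[C@H]1C(C)C | intermediate
13 | (1S,5R,6R)-3-{[(tert-butyldimethylsilyl)oxy]methyl}-5-hydroxy-4-oxo-6-(propan-2-yl)cyclohex-2-en-1-yl propanoate | CCC(=O)O[C@H]1C=C(CO[Si](C)(C)C(C)(C)C)C(=O)[C@H](O)[C@H]1C(C)C | intermediate
14 | [(tert-butyldimethylsilyl)oxy]acetaldehyde | O=CCO[Si](C)(C)C(C)(C)C | starting material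
15 | ethyl 2-(triphenylphosphoranylidene)propanoate | CCOC(=O)C(C)=P(c1ccccc1)(c1ccccc1)c1ccccc1 | starting material
16 | ethyl (2E)-4-[(tert-butyldimethylsilyl)oxy]-2-methylbut-2-enoate | CCOC(=O)/C(C)=C/CO[Si](C)(C)C(C)(C)C | intermediate
17 | (2E)-4-[(tert-butyldimethylsilyl)oxy]-2-methylbut-2-enoic acid | OC(=O)/C(C)=C/CO[Si](C)(C)C(C)(C)C | intermediate
18 | (2E)-4-[(tert-butyldimethylsilyl)oxy]-2-methylbut-2-enoic 2,4,6-trichlorobenzoic anhydride | O=C(OC(=O)/C(C)=C/CO[Si](C)(C)C(C)(C)C)c1c(Cl)cc(Cl)cc1Cl | intermediate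
19 | (1R,5S,6S)-3-{[(tert-butyldimethylsilyl)oxy]methyl}-2-oxo-5-(propanoyloxy)-6-(propan-2-yl)cyclohex-3-en-1-yl (2E)-4-[(tert-butyldimethylsilyl)oxy]-2-methylbut-2-enoate | CCC(=O)O[C@H]1C=C(CO[Si](C)(C)C(C)(C)C)C(=O)[C@H](OC(=O)/C(C)=C/CO[Si](C)(C)C(C)(C)C)[C@H]1C(C)C | intermediate
20 | (1R,5S,6S)-3-(hydroxymethyl)-2-oxo-5-(propanoyloxy)-6-(propan-2-yl)cyclohex-3-en-1-yl (2E)-4-hydroxy-2-methylbut-2-enoate | CCC(=O)O[C@H]1C=C(CO)C(=O)[C@H](OC(=O)/C(C)=C/CO)[C@H]1C(C)C | target

Total step count: 9. Longest linear sequence: 6 steps (steps 1, 3, 4, 5, 8 and 9).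

**Steps most likely to fail**

Step 3 (proposed method): the ring-closing aldol may proceed with poor facial discrimination, or the zinc catalyst may stall at enal 9 because the hindered ketone is enolised too slowly. Fallback: from 4 and 8 the annulation is run with LiOtBu (20 mol %) in THF at −40 → 0 °C (Michael/aldol through the lithium Z enolate in a closed transition state), which should give the racemic cis-hydroxy ketone rac-10 F1. Kinetic resolution with Burkholderia cepacia lipase and vinyl acetate in MTBE is then expected to acetylate the (8R,9R) enantiomer to the (8R,9R)-acetate F2 and to leave (8S,9S)-10, which is separated by chromatography and re-enters the route at 10.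

Step 4: hydride transfer from the hemiacetal to the ketone next to the spiro carbon may be slow, so that retro-aldol opening of 10 or self-condensation of propanal competes. Fallback: from 10, hydroxyl-directed reduction with Me4NBH(OAc)3 in MeCN–AcOH at −30 °C should give the anti-1,3-diol F3. One equivalent of propanoic anhydride with 2,4,6-collidine in CH2Cl2 at −20 °C should then acylate the less hindered allylic C4 hydroxyl (the C6 hydroxyl is flanked by the quaternary dithiane carbon and by CH–isopropyl), and the route is rejoined at 12.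

Step 5: the iodine oxidant may attack the free carbinol or the trisubstituted alkene through sulfonium intermediates, or the acid released may cleave the silyl ether. Fallback: from 12 the order is changed. The C6 hydroxyl is first esterified with acid 17 (through 18, DMAP, toluene, 60 °C) to give the dithiane diester F4, and the dithiane is then removed non-oxidatively by S-methylation and hydrolysis (MeI, CaCO3, MeCN–H2O, 45 °C), which rejoins the route at 19.

Further compounds
F1 | step 3 | racemic 11-{[(tert-butyldimethylsilyl)oxy]methyl}-9-hydroxy-8-(propan-2-yl)-1,5-dithiaspiro[5.5]undec-10-en-7-one, cis, (8S,9S) and (8R,9R) | O[C@H]1C=C(CO[Si](C)(C)C(C)(C)C)C2(SCCCS2)C(=O)[C@H]1C(C)C.O[C@@H]1C=C(CO[Si](C)(C)C(C)(C)C)C2(SCCCS2)C(=O)[C@@H]1C(C)C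
F2 | step 3 | (8R,9R)-11-{[(tert-butyldimethylsilyl)oxy]methyl}-7-oxo-8-(propan-2-yl)-1,5-dithiaspiro[5.5]undec-10-en-9-yl acetate (locants as in 10) | CC(=O)O[C@@H]1C=C(CO[Si](C)(C)C(C)(C)C)C2(SCCCS2)C(=O)[C@@H]1C(C)C
F3 | step 4 | (7R,8S,9S)-11-{[(tert-butyldimethylsilyl)oxy]methyl}-8-(propan-2-yl)-1,5-dithiaspiro[5.5]undec-10-ene-7,9-diol | O[C@H]1C=C(CO[Si](C)(C)C(C)(C)C)C2(SCCCS2)[C@H](O)[C@H]1C(C)C
F4 | step 5 | (7R,8S,9S)-11-{[(tert-butyldimethylsilyl)oxy]methyl}-9-(propanoyloxy)-8-(propan-2-yl)-1,5-dithiaspiro[5.5]undec-10-en-7-yl (2E)-4-[(tert-butyldimethylsilyl)oxy]-2-methylbut-2-enoate | CCC(=O)O[C@H]1C=C(CO[Si](C)(C)C(C)(C)C)C2(SCCCS2)[C@H](OC(=O)/C(C)=C/CO[Si](C)(C)C(C)(C)C)[C@H]1C(C)C
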